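The earlier runs and the new flask stem from a simulated flask from invented constants; scatter was added.

The target does not stay as made in these flasks: the isomer of the product grows beside it. Two chemists read the same runs and disagree about what this means for ochre, amber and violet, which differ in their time.

| flask | starting material | second substrate | reagent | free catalyst | remark | time |
|---|---|---|---|---|---|---|
| theta | 0.038 M | 0.0385 M | 0.231 M | 71 µM | run made earlier |  |
| beta | 0.058 M | 0.0385 M | 0.231 M | 71 µM | run made earlier |  |
| zeta | 0.077 M | 0.0385 M | 0.12 M | 71 µM | run made earlier |  |
| ochre | 0.077 M | 0.0385 M | 0.231 M | 71 µM |  | 5.0 d |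
| amber | 0.077 M | 0.0385 M | 0.231 M | 71 µM |  | 6.0 d |
| violet | 0.077 M | 0.0385 M | 0.231 M | 71 µM |  | 8.0 d |

| run | time / d | starting material / % | target / % | isomer of the product / % | catalyst intermediate A / % |
|---|---|---|---|---|---|
| theta | 0.417 | 67.5 | 28.9 | 3.2 | 0.5 |
| theta | 0.833 | 45.4 | 46.9 | 9.1 | 0 |
| theta | 1.25 | 30.2 | 56.6 | 12.7 | 0 |
| theta | 2.50 | 9.1 | 71.6 | 18.3 | 0 |
| theta | 5.00 | 0.5 | 77.1 | 20.5 | 0 |
| beta | 0.417 | 70.1 | 26.2 | 2.6 | 0 |
| beta | 0.833 | 50.1 | 42.9 | 8.2 | 0.7 |
| beta | 1.25 | 36.0 | 52.7 | 11.9 | 0 |
| beta | 2.50 | 12.5 | 69.9 | 17.9 | 0.6 |
| beta | 5.00 | 2.0 | 77.8 | 21.2 | 0 |
| zeta | 1.04 | 69.8 | 25.2 | 4.7 | 0 |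
| zeta | 2.08 | 52.6 | 38.4 | 9.8 | 0.3 |
| zeta | 3.00 | 44.2 | 44.4 | 10.4 | 0 |
| zeta | 4.00 | 36.5 | 50.0 | 12.9 | 0 |
| zeta | 5.00 | 31.2 | 53.8 | 13.4 | 0.4 |

(scatter of a reading: 0.5 percentage points)

- reactions considered so far: starting material + free catalyst <-> catalyst intermediate A; reagent + catalyst intermediate A -> free catalyst + target; second substrate + free catalyst <-> catalyst intermediate B; reagent + catalyst intermediate B -> free catalyst + second product; target + free catalyst <-> isomer of the product + free catalyst

- which of these there is most of at the end, counted by the starting material in it, ochre (starting material / isomer of the product / catalyst intermediate A / target)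
- which of these there is most of at the end, counted by the starting material in it, amber (starting material / isomer of the product / catalyst intermediate A / target)
- which of these there is most of at the end, counted by the starting material in it, violet (starting material / isomer of the product / catalyst intermediate A / target)
- how much there is at the end of the one of these that leads, in percent of the starting material charged: ochre
- how much there is at the end of the one of these that leads, in percent of the starting material charged: amber
- how much there is at the end of the one of these that leads, in percent of the starting material charged: violet

The first chemist holds that the target simply drains into the isomer. In the theta run the isomer rose from 3.2% to 9.1% between 0.417 d and 0.833 d. Dividing that gain by the average target and the time gives a drain of 0.374 d⁻¹. If the feed from starting material is taken as over by amber, her view puts the target in violet at 47.3% of its value in amber, so waiting costs yield.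

The second chemist takes the step between target and isomer as balanced, which is thermodynamic control. The same reckoning on the last two theta readings gives 0.0118 d⁻¹, far smaller than the early drain, so the apparent drain dies away while target is plentiful. She therefore carries one quantity, the balanced target share: target divided by target plus isomer, read at the last readings of theta and beta together. It comes to 78.8%. Her rule, for the late part of a run, where the reckoned drain has died away, is that target equals this share times whatever has left the starting material, so the target climbs with waiting.

The forecast stands on her side, with a share of its own, “target is about 78.5% of the converted material”. It names target as the leader in each flask, at 76.8% in ochre, 77.6% in amber and 78.2% in violet.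

The flasks give 76.6%, 77.7% and 78.5%, with target leading each time.

    starting material + free catalyst ⇌ catalyst intermediate A (K = 11.0 M⁻¹, k = 8600 M⁻¹ h⁻¹)
    reagent + catalyst intermediate A → free catalyst + target (k = 340 M⁻¹ h⁻¹)
    second substrate + free catalyst ⇌ catalyst intermediate B (K = 35.0 M⁻¹, k = 690 M⁻¹ h⁻¹)
    reagent + catalyst intermediate B → free catalyst + second product (k = 9000 M⁻¹ h⁻¹)
    target + free catalyst ⇌ isomer of the product + free catalyst, rate k5*[free catalyst]*[target] forward; the back reaction follows from the equilibrium constant (K = 0.270, k = 580 M⁻¹ h⁻¹)

Ochre keeps 2.83% of its starting material, and the share applied to the rest gives 76.6% target. The reason the target holds is the way back from isomer to target: with that way taken away, ochre ends at 6.33% target instead of 76.6%, and violet at 0.828%. That run without the way back is where the first chemist's picture of a one-way drain belongs, whatever its rate there.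

Take the neighbour of ochre with 0.058 M of reagent, and let the 0.0385 M of second substrate take its full measure of reagent. Reckoned so, what remains turns 25.3% of the starting material, and the share makes that 19.9% target. That flask gives 20.4% target and 74.1% starting material, with the reagent, its limiting reagent, down to 3.73% of its charge.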